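**Late E.** Over the last 3 readings of each run, the E left as a fraction of its charge averages 5.27% in the maple run and 10.5% in the oak run, a ratio of 0.502, with twice the E charged in maple. The birch run, with more Q than the oak run, shows 11.2%.

| setting | oak | birch | maple | flask |
|---|---|---|---|---|
| E | 16 mM | 16 mM | 32 mM | 16 mM |
| Q | 2.1 mM | 4.8 mM | 3.2 mM | 3.20 mM |
| Z | 80 µM | 80 µM | 80 µM | 80 µM |
| G | 17 µM | 17 µM | 17 µM | 17 µM |
| remark | run made earlier | run made earlier | run made earlier |  |
| time |  |  |  | 10 d |

| run | time / d | X / % | E / % |
|---|---|---|---|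
| oak | 0.500 | 36.5 | 49.3 |
| oak | 1.67 | 69.6 | 15.4 |
| oak | 3.00 | 76.2 | 13.4 |
| oak | 4.00 | 74.3 | 11.2 |
| oak | 6.00 | 74.2 | 10.6 |
| oak | 8.00 | 76.0 | 9.6 |
| birch | 0.500 | 29.0 | 40.9 |
| birch | 1.67 | 54.1 | 14.9 |
| birch | 3.00 | 58.6 | 11.5 |
| birch | 4.00 | 58.5 | 9.6 |
| birch | 6.00 | 59.0 | 11.9 |
| birch | 8.00 | 59.6 | 12.0 |
| maple | 0.625 | 52.6 | 37.0 |
| maple | 2.08 | 80.4 | 9.1 |
| maple | 4.00 | 83.2 | 5.7 |
| maple | 6.00 | 83.8 | 5.6 |
| maple | 8.00 | 85.8 | 4.5 |

(scatter of a reading: 1 percentage point)

- the average divides the monomer in chains by the number of chains begun, living and dead together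
- candidate steps: E + Z -> L + X; E + L -> X + L; X + L -> E + L; Q + E -> J; Z + G -> D
- the earlier runs do not show the number of chains; that part of a forecast is a guess

* average number of monomer units in a chain (chains begun, living or dead) at 10 d
* part of the E that has reacted at 10 d

**The floor.** So the readings point to a shared amount of E rather than a shared fraction. The floor, the free E at which E joining L and X leaving L balance, is read from them as 1.72 mM (the equilibrium monomer concentration). In this flask it is 10.7% of the charge, so c is about 89.3%. The oak run's X reads 76.2% at 3.00 d and 76.0% at 8.00 d, so this reckoning takes the flask at 10 d as having reached its floor.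

**Q's share.** In the birch run 28.4% of the E is in neither X nor E at the last reading, against a Q to E ratio of 30.0%; in maple it is 9.70% against 10.0%. So each Q is taken to remove one E. In this flask Q is then reckoned to take 20.0% of the charge, which leaves X at 69.3%.

**Chain count.** If each Z begins one chain, dp is 139. This is the weak link, since the runs do not show chains. If each G first removes one Z, 21.3% of it, dp becomes 176. This reckoning therefore holds dp as a range between those two values.

**Forecast.** It gives dp 170 (135 to 200) and c 89.7% (88.3% to 91%), reading the late E as “so this is a ceiling equilibrium”. Its numbers are close to the reckoning here, but not the same.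

**Result.** The flask gives dp 176 and c 89.2%, and the forecast held on both.

    E + Z → L + X (k = 30.0 /M/h)
    E + L → X + L, rate k2*[L]*[E] (k = 1100 /M/h)
    X + L → E + L, rate k3*[L] as long as [X] is above zero (k = 1.90 /h)
    Q + E → J (k = 73.0 /M/h)
    Z + G → D (k = 7.30 × 10⁵ /M/h)

**Floor again.** At 10.0 d L stands at 0.0630 mM and D at 0.0170 mM, with Z and G at 0% and 0% of their charge. The floor share of 10.7% stands beside this flask's E of 10.8%. A neighbour charged with 4.0 mM of E has a floor share of 43.0%, more than the 20.0% that Q leaves it. That neighbour ends with E at 20.0%, J at 80.0% and X at 0.0344%.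

The runs stem from a simulated flask for substances that don't exist; scatter was added.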